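**Retrosynthetic overview**

1. Target 18 ⇒ 7-O-silyl ether 17 ⇒ bis(1,1-dimethylallyl) ether 14: both C-prenyl bonds (at C6 and C3') come from O5 and O4' by a double aromatic Claisen shift. O5 has C6 as its only free ortho carbon, so no 8-prenyl isomer can form.
2. 14 ⇒ 4-methoxyflavan 12 (C4 one oxidation level lower, restored with DDQ) ⇒ ortho-hydroxy acetal 7 (ring A) + styrene 10 (ring B). A chiral-acid-catalysed oxa-[4+2] cycloaddition forms C3–C4 and O1–C2 together and sets C2.
3. Enabling feature: the phenol oxygen O1 on C8a is ortho to the benzylic carbon C4 on the trioxygenated ring A, so a C4 acetal ionises to an ortho-quinone methide (heterodiene O1=C8a–C4a=C4). O4', para to the vinyl group on ring B, makes C3 nucleophilic and stabilises charge at C2.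
4. Ring order: rings A and B are bought as aromatic rings (2,4,6-trihydroxybenzaldehyde, 4-hydroxybenzaldehyde). Ring C is the only ring formed, in the key step. One carbonate reagent 3 supplies both tertiary allyl ethers.

Key step: step 7

Remark: flavanone numbering is used (O1, C2, C3, C4, C4a, C5–C8, C8a, primed locants for ring B); C4 of 12 is drawn as the expected cis epimer (either C4 epimer converges in step 8), and the acid enantiomer to be used is the one that delivers (2S).

**Route**

Step 1
Reactants: 1 2-methylbut-3-en-2-ol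
Product: 3 tert-butyl 2-methylbut-3-en-2-yl carbonate, via lithium 2-methylbut-3-en-2-olate 2 (not isolated)
Conditions: n-BuLi, THF, −78 to 0 °C; Boc2O, 0 °C to rt; aqueous work-up
Reagents that add atoms: di-tert-butyl dicarbonate, CC(C)(C)OC(=O)OC(=O)OC(C)(C)C
Why: Alkoxycarbonylation of a tertiary lithium alkoxide with Boc2O is a standard way to tertiary allyl carbonates, and no stereocentre is involved.

Step 2
Reactants: 4 2,4,6-trihydroxybenzaldehyde
Product: 5 2,6-dihydroxy-4-(triisopropylsilyloxy)benzaldehyde
Conditions: iPr3SiCl (1.05 equiv), imidazole, DMF, 0 °C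
Reagents that add atoms: triisopropylsilyl chloride, CC(C)[Si](Cl)(C(C)C)C(C)C
Why: Regioselective phenol silylation should favour O4, the least hindered hydroxyl, because the 2- and 6-hydroxyls are flanked by and hydrogen-bonded to the formyl group and the silyl chloride is bulky.

Step 3
Reactants: 5 2,6-dihydroxy-4-(triisopropylsilyloxy)benzaldehyde; 3 tert-butyl 2-methylbut-3-en-2-yl carbonate
Product: 6 2-hydroxy-6-(2-methylbut-3-en-2-yloxy)-4-(triisopropylsilyloxy)benzaldehyde
Conditions: Pd(PPh3)4 (2 mol %), 3 (1.1 equiv), THF, 0 °C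
Reagents that add atoms: none
Why: In this Tsuji–Trost O-allylation (decarboxylative reverse prenylation of a phenol) zerovalent palladium ionises 3 to a 1,1-dimethylallyl complex and tert-butoxide, the phenoxide attacks the tertiary terminus under kinetic control at low temperature, the two ortho hydroxyls of 5 are equivalent, and the remaining one, chelated to the formyl group, should resist a second alkylation.

Step 4
Reactants: 6 2-hydroxy-6-(2-methylbut-3-en-2-yloxy)-4-(triisopropylsilyloxy)benzaldehyde
Product: 7 2-(dimethoxymethyl)-3-(2-methylbut-3-en-2-yloxy)-5-(triisopropylsilyloxy)phenol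
Conditions: HC(OMe)3, MeOH, pyridinium p-toluenesulfonate (cat.), rt; Et3N quench, used crude
Reagents that add atoms: trimethyl orthoformate, COC(OC)OC
Why: Acid-catalysed acetalisation is driven by the orthoformate, the weak acid should spare the tertiary allyl ether, and the basic quench keeps the ortho-hydroxy acetal from ionising before the next step.

Step 5
Reactants: 8 4-hydroxybenzaldehyde; 3 tert-butyl 2-methylbut-3-en-2-yl carbonate
Product: 9 4-(2-methylbut-3-en-2-yloxy)benzaldehyde
Conditions: Pd(PPh3)4 (1 mol %), 3 (1.2 equiv), THF, 0 °C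
Reagents that add atoms: none
Why: The same Tsuji–Trost O-allylation as in step 3 is applied to a simple phenol, with kinetic attack at the tertiary allyl terminus.

Step 6
Reactants: 9 4-(2-methylbut-3-en-2-yloxy)benzaldehyde
Product: 10 1-ethenyl-4-(2-methylbut-3-en-2-yloxy)benzene
Conditions: Ph3PCH3Br, KOtBu, THF, 0 °C to rt
Reagents that add atoms: methyltriphenylphosphonium bromide, C[P+](c1ccccc1)(c1ccccc1)c1ccccc1.[Br-]
Why: Wittig methylenation of a non-enolisable aryl aldehyde is reliable and leaves the tertiary allyl ether untouched.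

Step 7
Reactants: 7 2-(dimethoxymethyl)-3-(2-methylbut-3-en-2-yloxy)-5-(triisopropylsilyloxy)phenol; 10 1-ethenyl-4-(2-methylbut-3-en-2-yloxy)benzene (1.5 equiv)
Product: 12 (2S,4S)-4-methoxy-5-(2-methylbut-3-en-2-yloxy)-2-[4-(2-methylbut-3-en-2-yloxy)phenyl]-7-(triisopropylsilyloxy)chromane, via ortho-quinone methide 11 (not isolated)
Conditions: 3,3'-bis(2,4,6-triisopropylphenyl)-1,1'-binaphthyl-2,2'-diyl hydrogen phosphate (5 mol %), 5 Å MS, PhMe, −30 °C
Reagents that add atoms: none
Why: Proposed new method: the chiral phosphoric acid ionises acetal 7 with loss of methanol to ortho-quinone methide 11, held by the catalyst in its hydrogen-bonded or O-protonated form (a 2-hydroxyaryl oxocarbenium phosphate ion pair), and the electron-rich styrene 10 adds across the O1=C8a–C4a=C4 heterodiene, its terminal carbon bonding to C4 and O1 bonding to the benzylic carbon, so that C3–C4 and O1–C2 form in one inverse-electron-demand oxa-Diels–Alder event. The closest known reaction types are the chiral Brønsted acid-catalysed [4+2] cycloadditions of ortho-quinone methides with styrenes and of salicylaldehyde acetal-derived oxocarbenium ions with vinyl ethers, and the achiral acid-catalysed annulation of salicylaldehyde acetals with alkenes to 4-alkoxychromans; new here is the enantioselective use of a styrene with an alkoxy-substituted quinone methide. Ring C is closed as the six-membered ring of a [4+2] cycloaddition (in the stepwise limit, attack of the styrene on C4 followed by 6-endo capture of the C2 benzylic cation by O1). C4 and C2 are both set by the catalyst: the phosphate bound at O1 shields one face of the heterodiene and an endo approach of ring B gives the 2,4-cis adduct, the enantiomer of the acid being chosen so that C2 is S. Since C4 is erased in step 8, the step needs facial selectivity and cis selectivity of ring closure at the same time, which the tight ion pair and the short life of the cation at C2 should secure; chemoselectivity rests on the far higher nucleophilicity of the 4-alkoxystyrene than of the monosubstituted vinyl groups and on an acid weak enough, at low temperature, to ionise the acetal but not the tertiary allyl ethers.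

Step 8
Reactants: 12 (2S,4S)-4-methoxy-5-(2-methylbut-3-en-2-yloxy)-2-[4-(2-methylbut-3-en-2-yloxy)phenyl]-7-(triisopropylsilyloxy)chromane
Product: 14 (2S)-5-(2-methylbut-3-en-2-yloxy)-2-[4-(2-methylbut-3-en-2-yloxy)phenyl]-7-(triisopropylsilyloxy)chroman-4-one, via methyl hemiketal 13 (not isolated)
Conditions: 2,3-dichloro-5,6-dicyano-1,4-benzoquinone (DDQ, 1.3 equiv), CH2Cl2/pH 7 buffer, 0 °C
Reagents that add atoms: water, O
Why: DDQ should abstract hydride from C4, the methoxy-bearing benzylic position of the trioxygenated ring A (the mechanism of oxidative cleavage of electron-rich benzyl ethers), water adds to the cation and hemiketal 13 loses methanol to the aryl ketone, while C2, benzylic only to the less electron-rich ring B, keeps its configuration.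

Step 9
Reactants: 14 (2S)-5-(2-methylbut-3-en-2-yloxy)-2-[4-(2-methylbut-3-en-2-yloxy)phenyl]-7-(triisopropylsilyloxy)chroman-4-one
Product: 17 (2S)-5-hydroxy-2-[4-hydroxy-3-(3-methylbut-2-en-1-yl)phenyl]-6-(3-methylbut-2-en-1-yl)-7-(triisopropylsilyloxy)chroman-4-one, via ring A-rearranged monoether 15 (not isolated), via ring B-rearranged monoether 16 (not isolated)
Conditions: PhMe, 120 °C, sealed tube
Reagents that add atoms: none
Why: Two independent aromatic Claisen [3,3] rearrangements of aryl 1,1-dimethylallyl ethers, each followed by enolisation, deliver prenyl to C6 alone (C4a, the other ortho carbon of O5, is blocked) and to C3' (both ortho positions of O4' are equivalent), and the neutral aprotic medium should leave C2 untouched.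

Step 10
Reactants: 17 (2S)-5-hydroxy-2-[4-hydroxy-3-(3-methylbut-2-en-1-yl)phenyl]-6-(3-methylbut-2-en-1-yl)-7-(triisopropylsilyloxy)chroman-4-one
Product: 18 target
Conditions: Bu4NF, AcOH (1:1), THF, 0 °C
Reagents that add atoms: none
Why: Fluoride-mediated cleavage of the aryl silyl ether, buffered with acetic acid so that no phenoxide opens ring C by retro-oxa-Michael reaction, should free O7 with C2 still S and both prenyl groups intact.

**Compound list**

1 | 2-methylbut-3-en-2-ol | C=CC(C)(C)O | starting material
2 | lithium 2-methylbut-3-en-2-olate (not isolated) | [Li+].[O-]C(C)(C)C=C | intermediate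
3 | tert-butyl 2-methylbut-3-en-2-yl carbonate | C=CC(C)(C)OC(=O)OC(C)(C)C | intermediate
4 | 2,4,6-trihydroxybenzaldehyde | O=Cc1c(O)cc(O)cc1O | starting material
5 | 2,6-dihydroxy-4-(triisopropylsilyloxy)benzaldehyde | O=Cc1c(O)cc(O[Si](C(C)C)(C(C)C)C(C)C)cc1O | intermediate
6 | 2-hydroxy-6-(2-methylbut-3-en-2-yloxy)-4-(triisopropylsilyloxy)benzaldehyde | O=Cc1c(O)cc(O[Si](C(C)C)(C(C)C)C(C)C)cc1OC(C)(C)C=C | intermediate
7 | 2-(dimethoxymethyl)-3-(2-methylbut-3-en-2-yloxy)-5-(triisopropylsilyloxy)phenol | COC(OC)c1c(O)cc(O[Si](C(C)C)(C(C)C)C(C)C)cc1OC(C)(C)C=C | intermediate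
8 | 4-hydroxybenzaldehyde | O=Cc1ccc(O)cc1 | starting material
9 | 4-(2-methylbut-3-en-2-yloxy)benzaldehyde | O=Cc1ccc(OC(C)(C)C=C)cc1 | intermediate
10 | 1-ethenyl-4-(2-methylbut-3-en-2-yloxy)benzene | C=Cc1ccc(OC(C)(C)C=C)cc1 | intermediate
11 | ortho-quinone methide, 6-(methoxymethylidene)-5-(2-methylbut-3-en-2-yloxy)-3-(triisopropylsilyloxy)cyclohexa-2,4-dien-1-one (not isolated; exocyclic double bond configurationally labile) | COC=C1C(=O)C=C(O[Si](C(C)C)(C(C)C)C(C)C)C=C1OC(C)(C)C=C | intermediate
12 | (2S,4S)-4-methoxy-5-(2-methylbut-3-en-2-yloxy)-2-[4-(2-methylbut-3-en-2-yloxy)phenyl]-7-(triisopropylsilyloxy)chromane (2,4-cis) | CO[C@H]1C[C@@H](c3ccc(OC(C)(C)C=C)cc3)Oc2cc(O[Si](C(C)C)(C(C)C)C(C)C)cc(OC(C)(C)C=C)c21 | intermediate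
13 | methyl hemiketal, (2S)-4-methoxy-5-(2-methylbut-3-en-2-yloxy)-2-[4-(2-methylbut-3-en-2-yloxy)phenyl]-7-(triisopropylsilyloxy)chroman-4-ol (not isolated; C4 undefined) | COC1(O)C[C@@H](c3ccc(OC(C)(C)C=C)cc3)Oc2cc(O[Si](C(C)C)(C(C)C)C(C)C)cc(OC(C)(C)C=C)c21 | intermediate
14 | (2S)-5-(2-methylbut-3-en-2-yloxy)-2-[4-(2-methylbut-3-en-2-yloxy)phenyl]-7-(triisopropylsilyloxy)chroman-4-one | C=CC(C)(C)Oc1ccc([C@@H]2CC(=O)c3c(cc(O[Si](C(C)C)(C(C)C)C(C)C)cc3OC(C)(C)C=C)O2)cc1 | intermediate
15 | ring A-rearranged monoether, (2S)-5-hydroxy-6-(3-methylbut-2-en-1-yl)-2-[4-(2-methylbut-3-en-2-yloxy)phenyl]-7-(triisopropylsilyloxy)chroman-4-one (not isolated) | C=CC(C)(C)Oc1ccc([C@@H]2CC(=O)c3c(cc(O[Si](C(C)C)(C(C)C)C(C)C)c(CC=C(C)C)c3O)O2)cc1 | intermediate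
16 | ring B-rearranged monoether, (2S)-2-[4-hydroxy-3-(3-methylbut-2-en-1-yl)phenyl]-5-(2-methylbut-3-en-2-yloxy)-7-(triisopropylsilyloxy)chroman-4-one (not isolated) | CC(C)=CCc1cc([C@@H]2CC(=O)c3c(cc(O[Si](C(C)C)(C(C)C)C(C)C)cc3OC(C)(C)C=C)O2)ccc1O | intermediate
17 | (2S)-5-hydroxy-2-[4-hydroxy-3-(3-methylbut-2-en-1-yl)phenyl]-6-(3-methylbut-2-en-1-yl)-7-(triisopropylsilyloxy)chroman-4-one | CC(C)=CCc1cc([C@@H]2CC(=O)c3c(cc(O[Si](C(C)C)(C(C)C)C(C)C)c(CC=C(C)C)c3O)O2)ccc1O | intermediate
18 | (2S)-5,7-dihydroxy-2-[4-hydroxy-3-(3-methylbut-2-en-1-yl)phenyl]-6-(3-methylbut-2-en-1-yl)chroman-4-one | CC(C)=CCc1cc([C@@H]2CC(=O)c3c(cc(O)c(CC=C(C)C)c3O)O2)ccc1O | target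

**Step count**

Total steps: 10.
Longest linear sequence: 7 steps (steps 2, 3, 4, 7, 8, 9, 10 from 2,4,6-trihydroxybenzaldehyde 4; the branch through step 1 is equally long).

**Steps most likely to fail**

Step 7 (proposed new method). The ion-paired cycloaddition may show insufficient facial discrimination or insufficient cis/trans control of ring closure, so that material of low enantiomeric purity at C2 results. The fallback gives up asymmetric induction for resolution and uses known chemistry. It sets out from acetal 7 and styrene 10. An achiral acid (diphenyl hydrogen phosphate or Sc(OTf)3, CH2Cl2, −20 °C) should promote the known racemic annulation of a salicylaldehyde acetal with a styrene to the racemic 4-methoxyflavan F1. Oxidation with DDQ as in step 8 should give the racemic flavanone F2. Kinetic resolution by asymmetric transfer hydrogenation follows (Cp*RhCl[(R,R)-TsDPEN] or its antipode, whichever reduces the (2R)-ketone faster, HCO2H/Et3N, EtOAc, rt, stopped near half conversion). It should convert the (2R)-enantiomer into the cis-(2R,4R)-flavan-4-ol F3, which is removed by chromatography, and leave the (2S)-ketone. The route is rejoined at 14.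

Step 8. The quinone may lose site selectivity in the hydride abstraction, attacking the C2–H of the 4-alkoxybenzyl ether on ring B or oxidising further towards the flavone. The fallback replaces hydride abstraction by solvolysis and alcohol oxidation. It sets out from 12. The labile benzylic methyl ether is exchanged for hydroxyl by SN1 solvolysis (pyridinium p-toluenesulfonate cat., acetone/H2O, rt) to give the (2S)-flavan-4-ol F4 as a mixture of C4 epimers. Dess–Martin periodinane (NaHCO3, CH2Cl2, 0 °C) then oxidises it, and the route is rejoined at 14.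

Step 3. The palladium-mediated etherification may over-alkylate to the bis-ether, C-allylate the electron-rich ring, or isomerise the tertiary ether to the linear prenyl ether through reversible ionisation. The fallback builds the tertiary ether at the alkyne oxidation level. It sets out from 5. Copper-catalysed O-propargylation with 3-chloro-3-methylbut-1-yne (CuCl2 cat., DBU, MeCN, 0 °C) should give the 1,1-dimethylpropargyl ether F5. Semihydrogenation (H2, Pd/CaCO3 poisoned with Pb(OAc)2, quinoline, EtOAc, rt) then gives the alkene, and the route is rejoined at 6.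

**Further compounds**

F1 | step 7 | racemic cis-4-methoxy-5-(2-methylbut-3-en-2-yloxy)-2-[4-(2-methylbut-3-en-2-yloxy)phenyl]-7-(triisopropylsilyloxy)chromane (racemate of 12) | COC1CC(c3ccc(OC(C)(C)C=C)cc3)Oc2cc(O[Si](C(C)C)(C(C)C)C(C)C)cc(OC(C)(C)C=C)c21
F2 | step 7 | racemic 5-(2-methylbut-3-en-2-yloxy)-2-[4-(2-methylbut-3-en-2-yloxy)phenyl]-7-(triisopropylsilyloxy)chroman-4-one (racemate of 14) | C=CC(C)(C)Oc1ccc(C2CC(=O)c3c(cc(O[Si](C(C)C)(C(C)C)C(C)C)cc3OC(C)(C)C=C)O2)cc1
F3 | step 7 | (2R,4R)-5-(2-methylbut-3-en-2-yloxy)-2-[4-(2-methylbut-3-en-2-yloxy)phenyl]-7-(triisopropylsilyloxy)chroman-4-ol (2,4-cis) | O[C@@H]1C[C@H](c3ccc(OC(C)(C)C=C)cc3)Oc2cc(O[Si](C(C)C)(C(C)C)C(C)C)cc(OC(C)(C)C=C)c21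
F4 | step 8 | (2S)-5-(2-methylbut-3-en-2-yloxy)-2-[4-(2-methylbut-3-en-2-yloxy)phenyl]-7-(triisopropylsilyloxy)chroman-4-ol (C4 epimers) | OC1C[C@@H](c3ccc(OC(C)(C)C=C)cc3)Oc2cc(O[Si](C(C)C)(C(C)C)C(C)C)cc(OC(C)(C)C=C)c21
F5 | step 3 | 2-hydroxy-6-(2-methylbut-3-yn-2-yloxy)-4-(triisopropylsilyloxy)benzaldehyde | O=Cc1c(O)cc(O[Si](C(C)C)(C(C)C)C(C)C)cc1OC(C)(C)C#C
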